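**Strategy.** Side-chain numbering runs from C1' (ArOCH2) to C7' (=CMe2). C1' and C4' are cis on the C2'–C3' oxirane and C5' carries oxygen. C1' to C5' and that oxygen can therefore be tied into a six-membered enoate lactone whose ring alkene C2'=C3' must be Z. Everything rests on that ring. Nucleophilic epoxidation of (S)-4-methyl-6-isobutenyl-5,6-dihydropyran-2-one forms both oxirane C–O bonds at once, relays C5' to C3' and C2', and ignores the electron-rich C6'=C7' alkene. The precursor is built by catalytic asymmetric propargylation, carboxylation and syn-methylcupration, which guarantees the Z geometry. Borohydride opening and a primary-selective Mitsunobu etherification complete the target.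

Key step: step 4

Assumption: (S)-TRIP is taken to send the allenylboronate to the Si face of 3-methylbut-2-enal, by analogy with the Re-face additions to aryl and alkenyl aldehydes promoted by the (R)-acid; MTPA ester analysis of the resulting alcohol checks this before scale-up.

**Step 1**
Reactants: 1 3-methylbut-2-enal; 2 allenylboronic acid pinacol ester
Product: 4 (S)-6-methylhept-5-en-1-yn-4-ol, via O-boryl ether 3 (not isolated)
Conditions: 2 (1.3 equiv), (S)-TRIP [(S)-3,3'-bis(2,4,6-triisopropylphenyl)-BINOL hydrogen phosphate, 10 mol %], 4 Å MS, PhMe, −20 °C; aq. NaHCO3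
Reagents that add atoms: none
Why: Chiral phosphoric acid-catalysed allenylboration (asymmetric propargylation of an aldehyde) runs through a closed six-membered SE2' transition state, so only the homopropargylic alcohol should form, and the (S)-catalyst pocket should expose the Si face of the formyl group, which sets C5' as S.

**Step 2**
Reactants: 4 (S)-6-methylhept-5-en-1-yn-4-ol
Product: 7 methyl (5S)-5-hydroxy-7-methyloct-6-en-2-ynoate, via TMS ether 5 (not isolated), via silylated ynoate 6 (not isolated)
Conditions: n-BuLi (1.0 equiv), THF, −78 °C, then TMSCl (1.05 equiv), −78 → 0 °C; n-BuLi (1.1 equiv), −78 °C, then ClCO2Me (1.3 equiv), −78 → −20 °C; 10% citric acid, MeOH, 0 °C → rt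
Reagents that add atoms: methyl chloroformate, COC(=O)Cl; chlorotrimethylsilane, C[Si](C)(C)Cl (its atoms stay only in 5 and 6)
Why: Transient O-silylation followed by C-acylation of the lithium acetylide with a chloroformate is standard alkynoate synthesis, the citric acid work-up should remove only the labile trimethylsilyl ether, the linear alkyne keeps 7 from lactonising, and C5' is not involved.

**Step 3**
Reactants: 7 methyl (5S)-5-hydroxy-7-methyloct-6-en-2-ynoate
Product: 9 (S)-4-methyl-6-(2-methylprop-1-enyl)-5,6-dihydro-2H-pyran-2-one, via Z-hydroxy enoate 8 (not isolated)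
Conditions: Me2CuLi (2.5 equiv, from CuI and MeLi), THF, −78 °C; sat. aq. NH4Cl at −78 °C; crude in CH2Cl2, PPTS (5 mol %), rt → 40 °C
Reagents that add atoms: methyllithium (delivered as Me2CuLi), [Li]C
Why: Conjugate syn-carbocupration of an alkynoate at low temperature followed by protonation of the alkenylcopper species with retention should put the new C3' methyl trans to the ester, so C4' and C1' end up cis (2Z) and the C5' hydroxyl can close the six-membered lactone by acid-catalysed transesterification (6-exo-trig) without touching C5'.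

**Step 4**
Reactants: 9 (S)-4-methyl-6-(2-methylprop-1-enyl)-5,6-dihydro-2H-pyran-2-one
Product: 11 (1R,4S,6R)-6-methyl-4-(2-methylprop-1-enyl)-3,7-dioxabicyclo[4.1.0]heptan-2-one, via peroxy enolate 10 (not isolated)
Conditions: t-BuOOH (5.5 M in decane, 2.0 equiv), n-BuLi (1.5 equiv), THF, −78 °C; then 9, −78 → −20 °C; pH 7 phosphate buffer
Reagents that add atoms: tert-butyl hydroperoxide, CC(C)(C)OO
Why: This is a Weitz–Scheffer epoxidation: LiOOt-Bu attacks the β-carbon C3' of the lactone enoate to give lithium enolate 10, and C2' of that enolate then displaces tert-butoxide from the inner peroxide oxygen, so both oxirane C–O bonds arise in one flask. The only ring closed is the oxirane, in a 3-exo-tet mode. C3' is governed by C5', because in the half-chair that keeps the isobutenyl group pseudoequatorial the stereoelectronically required axial approach is open only on the opposite face, and only that adduct can align its O–O bond with the enolate π system without pushing the isobutenyl group axial, so a reversible addition still drains to the anti isomer. C2' is governed by ring strain alone, since an oxirane can be fused to the six-membered lactone only in cis fashion, which also locks C1' and C4' cis. The step needs chemoselectivity between two trisubstituted alkenes and gets it from polarity, as an anionic peroxide reacts with the electron-poor C2'=C3' bond and not with the electron-rich C6'=C7' bond. The closest known reaction type is the basic peroxide epoxidation of 6-substituted and of 4-methyl-5,6-dihydropyran-2-ones, and the water-free lithium peroxide, buffered by excess hydroperoxide at low temperature, is chosen to suppress saponification and γ-deprotonation with loss of the allylic carboxylate.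

**Step 5**
Reactants: 11 (1R,4S,6R)-6-methyl-4-(2-methylprop-1-enyl)-3,7-dioxabicyclo[4.1.0]heptan-2-one
Product: 12 [(2S,3R)-3-[(2S)-2-hydroxy-4-methylpent-3-enyl]-3-methyloxiran-2-yl]methanol
Conditions: NaBH4 (2.5 equiv), EtOH, 0 °C → rt; H2O
Reagents that add atoms: none
Why: Borohydride reduction of a carbonyl activated by an α-oxygen, known for glycidic esters and sugar lactones, should take the lactone through to the primary alcohol and so release the C5' hydroxyl, while the trisubstituted oxirane, the alkene and all three stereocentres stay untouched.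

**Step 6**
Reactants: 12 [(2S,3R)-3-[(2S)-2-hydroxy-4-methylpent-3-enyl]-3-methyloxiran-2-yl]methanol; 13 7-hydroxy-8-methoxycoumarin
Product: 14 7-{[(2S,3R)-3-[(2S)-2-hydroxy-4-methylpent-3-enyl]-3-methyloxiran-2-yl]methoxy}-8-methoxy-2H-chromen-2-one
Conditions: 13 (1.2 equiv), PPh3 (1.15 equiv), DIAD (1.1 equiv, slow addition), THF (0.3 M), 0 °C → rt
Reagents that add atoms: none
Why: In this Mitsunobu etherification the unhindered primary C1' hydroxyl should form the alkoxyphosphonium salt much faster than the secondary C5' hydroxyl, the acidic hydroxycoumarin supplies a phenoxide that should outrun the neutral C5' hydroxyl as nucleophile, and because C1' is not stereogenic all three stereocentres are carried over unchanged.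

**Compound list**
1 | 3-methylbut-2-enal | CC(C)=CC=O | starting material
2 | allenylboronic acid pinacol ester [4,4,5,5-tetramethyl-2-(propa-1,2-dienyl)-1,3,2-dioxaborolane] | C=C=CB1OC(C)(C)C(C)(C)O1 | starting material
3 | (S)-4,4,5,5-tetramethyl-2-[(6-methylhept-5-en-1-yn-4-yl)oxy]-1,3,2-dioxaborolane | C#CC[C@H](OB1OC(C)(C)C(C)(C)O1)C=C(C)C | intermediate
4 | (S)-6-methylhept-5-en-1-yn-4-ol | C#CC[C@H](O)C=C(C)C | intermediate
5 | (S)-trimethyl[(6-methylhept-5-en-1-yn-4-yl)oxy]silane | C#CC[C@H](O[Si](C)(C)C)C=C(C)C | intermediate
6 | methyl (5S)-7-methyl-5-(trimethylsilyloxy)oct-6-en-2-ynoate | COC(=O)C#CC[C@H](O[Si](C)(C)C)C=C(C)C | intermediate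
7 | methyl (5S)-5-hydroxy-7-methyloct-6-en-2-ynoate | COC(=O)C#CC[C@H](O)C=C(C)C | intermediate
8 | methyl (2Z,5S)-5-hydroxy-3,7-dimethylocta-2,6-dienoate | COC(=O)/C=C(/C)C[C@H](O)C=C(C)C | intermediate
9 | (S)-4-methyl-6-(2-methylprop-1-enyl)-5,6-dihydro-2H-pyran-2-one | O=C1C=C(C)C[C@H](O1)C=C(C)C | intermediate
10 | lithium (4R,6S)-4-(tert-butylperoxy)-4-methyl-6-(2-methylprop-1-enyl)-5,6-dihydro-4H-pyran-2-olate | [Li+].[O-]C1=C[C@](C)(OOC(C)(C)C)C[C@H](O1)C=C(C)C | intermediate
11 | (1R,4S,6R)-6-methyl-4-(2-methylprop-1-enyl)-3,7-dioxabicyclo[4.1.0]heptan-2-one (oxirane oxygen anti to the isobutenyl group) | O=C1[C@@H]2O[C@]2(C)C[C@H](O1)C=C(C)C | intermediate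
12 | [(2S,3R)-3-[(2S)-2-hydroxy-4-methylpent-3-enyl]-3-methyloxiran-2-yl]methanol | OC[C@@H]1O[C@]1(C)C[C@H](O)C=C(C)C | intermediate
13 | 7-hydroxy-8-methoxycoumarin | COc1c(O)ccc2ccc(=O)oc12 | starting material
14 | 7-{[(2S,3R)-3-[(2S)-2-hydroxy-4-methylpent-3-enyl]-3-methyloxiran-2-yl]methoxy}-8-methoxy-2H-chromen-2-one | COc1c(OC[C@@H]2O[C@]2(C)C[C@H](O)C=C(C)C)ccc2ccc(=O)oc12 | target

Total step count: 6
Longest linear sequence: 6 steps (1 → 4 → 7 → 9 → 11 → 12 → 14)

**Steps most likely to fail**

**Step 4.**
- Risk: conjugate addition at the fully substituted C3' may be slower than base-induced loss of the template. That loss can occur by γ-deprotonation followed by expulsion of the allylic carboxylate, or by acyl attack that opens the lactone. Facial discrimination may also erode if the half-chair flips.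
- Fallback: a reagent-controlled electrophilic epoxidation of an acyclic Z-allylic alcohol, setting out from 7 and rejoining the route at 12.
  - The C5' hydroxyl of 7 is silylated (TBSCl, imidazole, DMF) to methyl (5S)-5-[(tert-butyldimethylsilyl)oxy]-7-methyloct-6-en-2-ynoate F1.
  - Me2CuLi in THF at −78 °C gives methyl (2Z,5S)-5-[(tert-butyldimethylsilyl)oxy]-3,7-dimethylocta-2,6-dienoate F2, which cannot lactonise.
  - DIBAL-H (CH2Cl2, −78 °C) gives (2Z,5S)-5-[(tert-butyldimethylsilyl)oxy]-3,7-dimethylocta-2,6-dien-1-ol F3.
  - Sharpless asymmetric epoxidation (Ti(OiPr)4, L-(+)-diethyl tartrate, t-BuOOH, 4 Å MS, CH2Cl2, −20 °C) is directed only by the free C1' hydroxyl. For a nerol-type (Z)-3-methylalk-2-en-1-ol it should deliver the (2S,3R)-epoxide [(2S,3R)-3-{(2S)-2-[(tert-butyldimethylsilyl)oxy]-4-methylpent-3-enyl}-3-methyloxiran-2-yl]methanol F4.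
  - TBAF buffered with AcOH (THF, 0 °C) then returns 12.

**Step 6.**
- Risk: the secondary allylic hydroxyl may also be activated. Intramolecular ether closure of that hydroxyl onto the activated C1', which the cis-oxirane pre-organises, may lower chemoselectivity.
- Fallback: the redox condensation is replaced by a two-stage Williamson-type alkylation, setting out from 12 and ending at 14.
  - Selective sulfonylation of the primary hydroxyl (TsCl 1.05 equiv, Et3N, CH2Cl2, −10 °C) gives [(2S,3R)-3-[(2S)-2-hydroxy-4-methylpent-3-enyl]-3-methyloxiran-2-yl]methyl 4-methylbenzenesulfonate F5.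
  - F5 is displaced at C1' by the preformed phenoxide of 13 used in excess (Cs2CO3, DMF, rt) to reach 14.

**Step 1.**
- Risk: addition to the deactivated β,β-disubstituted enal may be sluggish, so that the uncatalysed background allenylboration erodes enantioselectivity.
- Fallback: the asymmetric C–C bond formation is replaced by a resolution, setting out from 1 and coming back at 4.
  - A zinc Barbier reaction with propargyl bromide (Zn, THF/sat. aq. NH4Cl, 0 °C) gives racemic 6-methylhept-5-en-1-yn-4-ol F6.
  - Lipase-catalysed kinetic resolution follows (immobilised Candida antarctica lipase B, vinyl acetate, MTBE, 30 °C). It should acetylate the enantiomer that places the bulkier isobutenyl group in the large pocket, giving (R)-6-methylhept-5-en-1-yn-4-yl acetate F7.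
  - The S alcohol is left behind and, after chromatography, is 4.

**Further compounds**
F1 | step 4 | methyl (5S)-5-[(tert-butyldimethylsilyl)oxy]-7-methyloct-6-en-2-ynoate | COC(=O)C#CC[C@H](O[Si](C)(C)C(C)(C)C)C=C(C)C
F2 | step 4 | methyl (2Z,5S)-5-[(tert-butyldimethylsilyl)oxy]-3,7-dimethylocta-2,6-dienoate | COC(=O)/C=C(/C)C[C@H](O[Si](C)(C)C(C)(C)C)C=C(C)C
F3 | step 4 | (2Z,5S)-5-[(tert-butyldimethylsilyl)oxy]-3,7-dimethylocta-2,6-dien-1-ol | OC/C=C(/C)C[C@H](O[Si](C)(C)C(C)(C)C)C=C(C)C
F4 | step 4 | [(2S,3R)-3-{(2S)-2-[(tert-butyldimethylsilyl)oxy]-4-methylpent-3-enyl}-3-methyloxiran-2-yl]methanol | OC[C@@H]1O[C@]1(C)C[C@H](O[Si](C)(C)C(C)(C)C)C=C(C)C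
F5 | step 6 | [(2S,3R)-3-[(2S)-2-hydroxy-4-methylpent-3-enyl]-3-methyloxiran-2-yl]methyl 4-methylbenzenesulfonate | Cc1ccc(cc1)S(=O)(=O)OC[C@@H]1O[C@]1(C)C[C@H](O)C=C(C)C
F6 | step 1 | racemic 6-methylhept-5-en-1-yn-4-ol | C#CCC(O)C=C(C)C
F7 | step 1 | (R)-6-methylhept-5-en-1-yn-4-yl acetate | C#CC[C@@H](OC(C)=O)C=C(C)C
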